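How far does the excess of right-handed substrate climb in this flask by 10 d? Reckon it from two rates: the fractional loss per day of each substrate.

| flask | left-handed substrate | right-handed substrate | gas | free catalyst | remark | time |
|---|---|---|---|---|---|---|
| oak | 0.020 M | 0.020 M | 4.7 mM (held) | 1.1 mM | run made earlier |  |
| elm | 0.020 M | 0.020 M | 4.7 mM (held) | 1.8 mM | run made earlier |  |
| flask | 0.020 M | 0.020 M | 4.7 mM (held) | 0.80 mM |  | 10 d |

| run | time / d | right-handed substrate / % | left-handed substrate / % |
|---|---|---|---|
| oak | 1.67 | 48.1 | 32.1 |
| oak | 3.00 | 48.8 | 19.9 |
| oak | 5.00 | 47.8 | 7.6 |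
| oak | 6.00 | 46.2 | 4.7 |
| oak | 8.00 | 45.6 | 0.6 |
| oak | 10.0 | 45.1 | 0 |
| elm | 0.625 | 48.1 | 41.2 |
| elm | 2.08 | 47.7 | 22.8 |
| elm | 4.00 | 46.6 | 5.7 |
| elm | 5.00 | 46.4 | 2.8 |
| elm | 8.00 | 43.5 | 0.4 |
| elm | 10.0 | 41.7 | 0.4 |

(scatter of a reading: 0.5 percentage points)

- free catalyst is single-handed; left-handed substrate and right-handed substrate are mirror images of each other, charged as a racemate, each of them at the stated concentration
- at the start none of partner is dissolved
- what was read earlier has a scatter of 0.5 percentage points, one standard deviation
- steps thought possible: free catalyst + left-handed substrate <-> catalyst intermediate A; free catalyst + right-handed substrate <-> catalyst intermediate B; partner + catalyst intermediate A -> free catalyst + left-handed product; partner + catalyst intermediate B -> free catalyst + right-handed product; gas <-> partner; partner -> decomposed reagent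

- whether the excess of right-handed substrate over left-handed substrate among what is left of the two reaches 90% by 10 d (yes / no)
- the highest excess of right-handed substrate over left-handed substrate among what is left of the two up to 10 d

1. Divide the left-handed rate by the right-handed one and time drops out. The ratio of the logarithmic falls is the selectivity factor. Taken from the first reading to 6.00 d in oak and to 5.00 d in elm, both runs pooled, it reads 60.4.

2. The right-handed fall from first to last reading, pooled per catalyst and scaled to 0.80 mM, gives 0.00637 d⁻¹ for this flask. The ratio then gives the left-handed rate, 0.385 d⁻¹.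

3. By my reckoning, the flask keeps 93.8% of its right-handed charge and 2.13% of its left-handed charge at 10 d. That is an excess of 95.6%, still rising, and 90% falls at 7.78 d.

4. The forecast says yes, with a top of 96.5% (93% to 99%), slightly above mine, and that “the top falls at the end”.

The flask gives yes and a top of 94.9%.

    free catalyst + left-handed substrate ⇌ catalyst intermediate A (K = 42.0 M⁻¹, k = 45.0 M⁻¹ min⁻¹)
    free catalyst + right-handed substrate ⇌ catalyst intermediate B (K = 53.0 M⁻¹, k = 35.0 M⁻¹ min⁻¹)
    partner + catalyst intermediate A → free catalyst + left-handed product (k = 7.00 M⁻¹ min⁻¹)
    partner + catalyst intermediate B → free catalyst + right-handed product (k = 0.0820 M⁻¹ min⁻¹)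
    gas ⇌ partner, rate k5*(csat - [partner]) (kL = 0.00150 min⁻¹)
    partner → decomposed reagent (k = 6.50 × 10⁻⁴ min⁻¹)

The flask passes 90% at 8.58 d, and at 10 d it keeps 93% of its right-handed charge and 2.4% of its left-handed charge. Between 1.00 d and 10.0 d its own ratio reads 60.6. The largest single effect on the excess in this flask at 10 d is the return of catalyst intermediate B to free catalyst and right-handed substrate. With that step taken away, the excess at 10 d goes from 94.9% to −10.0%, and the part reacted falls from 52.5% to 9.48%.

All runs were computed from invented constants.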